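(The data were generated by integration with constants of no real substance; noise was put on by code.)

You asked for a quick number, so start from a contrast: between 60.0 min and 120 min the oak run, your flask so far, loses 7.7 percentage points of its starting material, yet its first product reads 14.7 %, 15.6 % and 14.7 %, flat within the scatter.

| flask | starting material | reagent | temperature | remark | time |
|---|---|---|---|---|---|
| oak | 0.20 M | 0.22 M | 80 °C | the very flask that is asked about, followed so far |  |
| maple | 0.40 M | 0.22 M | 86 °C | run made earlier |  |
| flask | 0.20 M | 0.220 M | 80 °C |  | 2.5 h |

- oak (time / min: first product / %, starting material / %): 8.00: 28.3, 56.4; 25.0: 19.6, 28.6; 40.0: 17.7, 17.3; 60.0: 14.7, 12.6; 90.0: 15.6, 7.4; 120: 14.7, 4.9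
- maple (time / min: first product / %, starting material / %): 2.00: 18.2, 81.0; 6.00: 18.7, 62.5; 12.0: 16.0, 52.8; 20.0: 12.0, 48.9; 25.0: 11.9, 47.0; 30.0: 11.9, 47.3

(each reading ± 1 percentage point)

- west: at 2.5 h raise the temperature by 25 K, then wait 50 min
- north-west: at 2.5 h add reagent, 100 % of the amount charged, then wait 50 min
- south-west: change nothing and wait 50 min more
- south-east: at 2.5 h take out 90 % of the first product then present, then wait 50 min

- first product that was removed still counts
- additions bring no volume worth counting

1. first product, in percent of the starting material first charged, at 2.5 h
2. what to do for the largest gain in first product; "none" if nothing gains more than 2 percentage points (west / north-west / south-west / south-east / none)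
3. first product present, with what was taken out counted in, in percent of the starting material first charged, after west
4. first product present, with what was taken out counted in, in percent of the starting material first charged, after south-east

So work with the fraction left. Take the product share, the selectivity: first product divided by one minus the fraction of starting material left. Over those three oak readings it is 16.4 %. With nearly equal charges, the inverse of the fraction left, less one, grows in step with time, so I expect 3.96 % left at 2.5 h. My number for now is therefore 15.7 %.

By my reckoning, waiting or adding reagent turns over the starting material left, worth 0.65 points at that share, which is less than the 2 points margin. South-east removes 90 % of the first product; if the rest of the pool returns to the same share, the total is 27.5 %. West beats that if the share passes 28.6 % after a rise of 25 K. Maple, at 86 °C and 0.40 M of starting material, reads 22.8 %, higher than oak at 80 °C and 0.20 M. Two settings differ between those runs, so west is my cautious choice and I give no figure for it.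

Your forecast says 15.5 %, west, 50 % after west and 27.6 % after south-east, adding: “This extrapolation is uncertain.”

The flask gives 15.7 % and west, with 31.9 % after west, below your 50 %, and 27.5 % after south-east.

    starting material + reagent → first product (k = 0.00750 /M/s, Ea = 56.0 kJ/mol)
    reagent + first product → double product (k = 3.60 × 10⁻⁴ /M/s, Ea = 92.0 kJ/mol)
    reagent + double product → triple product (k = 0.0150 /M/s, Ea = 53.0 kJ/mol)
    reagent + triple product ⇌ tetra adduct (K = 10.0 /M, k = 0.0160 /M/s, Ea = 83.0 kJ/mol, ΔH = −33.0 kJ/mol)
    first product ⇌ isomer of the product (K = 5.00, k = 0.00200 /s, Ea = 105 kJ/mol, ΔH = −43.0 kJ/mol)
    (constants at 80 °C)

With 4.5 % of the starting material left, the share gives 15.7 % for this flask. Take the neighbour flask charged with 0.13 M of reagent, 0.650 equiv: the reagent allows 65.0 % of the starting material to react, and the share then gives 10.6 %. That flask, with reagent as the limiting reagent, ends with 0.25 % of its reagent, 36 % of its starting material and 10.6 % of first product.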